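## Retrosynthetic overview

1. The strategy rests on the single carbocycle. Take C1 = C(Me)OH, C2 = CHBr, C4 = the chain-bearing CH and C2' = the first chain carbon. The atoms C3–C2–C1(Me)–C6–C5–C4–C2'(Me) are then a geranyl chain (geranyl C1 to C7) folded back on itself. The cis Br/OH pair on C2/C1 is what an anti Br/O addition to its (E)-2,3-olefin gives.
2. 29 ⇒ 28 (silyl ether off) ⇒ C5'–C6' bond, made from dienyl boronate 22 and the lithiated benzoate of (S)-sulcatol 24; this sets C6'.
3. 22 ⇒ enal 19 ⇒ enoate 17 ⇒ methyl ketone 14 ⇒ isopropenylcyclohexane 12. C3' and C4' come from the phosphonoacetate and C5' from the geminal bis(boronate).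
4. 12 ⇒ ring bond C3–C4, which closes the only ring, in step 7. The allylsilane attacks the C2–C3 bromonium ion released from β-bromo triflate 9; this sets C4.
5. 9 ⇒ bromodiol 7 ⇒ Sharpless epoxide 6 (sets C1, then C2 by inversion) ⇒ allylsilane 5 ⇒ geranyl acetate 1.

Key step: step 7

Remark on the chemistry: 23 is taken as the purchased single (S)-enantiomer; ring atoms are C1–C6, side-chain atoms are C1'–C11' (C2' on the ring, C6' the acyclic carbinol), and acyclic compounds 1–9 keep geraniol numbering (geranyl C1 = ring C3, C2 = ring C2, C3 = ring C1, C6 = ring C4, C7 = C2').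

## Route

Step 1
Reactants: 1 geranyl acetate
Product: 2 (2E,6E)-8-hydroxy-3,7-dimethylocta-2,6-dien-1-yl acetate
Conditions: SeO2 (0.1 equiv), t-BuOOH (2 equiv), salicylic acid (0.1 equiv), CH2Cl2, 0 °C to rt
Reagents that add atoms: selenium dioxide O=[Se]=O (catalytic oxygen carrier); tert-butyl hydroperoxide CC(C)(C)OO (terminal oxygen source)
Why: Catalytic SeO2 allylic oxidation (ene reaction, then [2,3]-sigmatropic shift) picks the electron-richer 6,7-olefin and the methyl group trans to the chain, so the CH2OH group should end up (E), while the 2,3-olefin is deactivated by the allylic acetate.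

Step 2
Reactants: 2 (2E,6E)-8-hydroxy-3,7-dimethylocta-2,6-dien-1-yl acetate
Product: 3 (2E,6E)-8-chloro-3,7-dimethylocta-2,6-dien-1-yl acetate
Conditions: PPh3, CCl4, reflux
Reagents that add atoms: carbon tetrachloride ClC(Cl)(Cl)Cl
Why: The Appel chlorination replaces the primary allylic hydroxyl by SN2 displacement of the oxyphosphonium group, without allylic transposition or loss of olefin geometry, and the acetate is inert.

Step 3
Reactants: 3 (2E,6E)-8-chloro-3,7-dimethylocta-2,6-dien-1-yl acetate
Product: 5 (2E,6E)-3,7-dimethyl-8-(trimethylsilyl)octa-2,6-dien-1-ol, via allyltrichlorosilane 4 (not isolated)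
Conditions: HSiCl3, Et3N, CuCl (5 mol %), Et2O, 0 °C to rt; then MeMgBr (excess), Et2O, 0 °C to rt; NH4Cl aq.
Reagents that add atoms: trichlorosilane Cl[SiH](Cl)Cl; methylmagnesium bromide C[Mg]Br
Why: The CuCl/amine-promoted Benkeser-type trichlorosilylation of a primary allylic chloride places silicon on the primary carbon with the olefin geometry kept, and the Grignard reagent then turns SiCl3 into SiMe3 and cleaves the acetate in the same flask.

Step 4
Reactants: 5 (2E,6E)-3,7-dimethyl-8-(trimethylsilyl)octa-2,6-dien-1-ol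
Product: 6 {(2R,3R)-3-methyl-3-[(3E)-4-methyl-5-(trimethylsilyl)pent-3-en-1-yl]oxiran-2-yl}methanol
Conditions: Ti(OiPr)4 (10 mol %), D-(−)-diethyl tartrate (12 mol %), t-BuOOH (anhydrous, decane), 4 Å molecular sieves, CH2Cl2, −20 °C
Reagents that add atoms: tert-butyl hydroperoxide CC(C)(C)OO
Why: In the Sharpless asymmetric epoxidation the tetravalent titanium centre binds the allylic alcohol, so only the 2,3-olefin reacts and the allylsilane olefin is left alone, and the D-(−)-tartrate ligand directs oxygen to the face that gives the (2R,3R)-epoxide, which fixes ring C1.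

Step 5
Reactants: 6 {(2R,3R)-3-methyl-3-[(3E)-4-methyl-5-(trimethylsilyl)pent-3-en-1-yl]oxiran-2-yl}methanol
Product: 7 (2S,3R,6E)-2-bromo-3,7-dimethyl-8-(trimethylsilyl)oct-6-ene-1,3-diol
Conditions: NaBr, B(OMe)3, DMF, 50 °C; then H2O
Reagents that add atoms: sodium bromide [Na+].[Br-]
Why: In the borate-mediated C2-selective halide opening of a 2,3-epoxy alcohol, boron ties the C1 oxygen to the epoxide oxygen and bromide attacks the secondary C2 rather than the fully substituted C3 in an SN2 manner, so inversion at C2 gives the (2S,3R) anti bromohydrin under conditions too mild to harm the allylsilane.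

Step 6
Reactants: 7 (2S,3R,6E)-2-bromo-3,7-dimethyl-8-(trimethylsilyl)oct-6-ene-1,3-diol
Product: 9 (2S,3R,6E)-2-bromo-3,7-dimethyl-3-(triethylsilyloxy)-8-(trimethylsilyl)oct-6-en-1-yl trifluoromethanesulfonate, via hydroxy triflate 8 (not isolated)
Conditions: Tf2O (1.05 equiv), 2,6-lutidine (3 equiv), CH2Cl2, −78 °C; then Et3SiOTf (1.3 equiv), −78 to −20 °C; cold NaHCO3 aq., short silica plug, used at once
Reagents that add atoms: trifluoromethanesulfonic anhydride O=S(=O)(OS(=O)(=O)C(F)(F)F)C(F)(F)F; triethylsilyl trifluoromethanesulfonate CC[Si](CC)(CC)OS(=O)(=O)C(F)(F)F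
Why: In this one-pot sulfonylation–silylation of a diol, Tf2O takes only the primary hydroxyl at −78 °C and the silyl triflate then caps the tertiary one, no bond at C2 or C3 is touched, and the hindered base keeps acid away from the allylsilane.

Step 7
Reactants: 9 (2S,3R,6E)-2-bromo-3,7-dimethyl-3-(triethylsilyloxy)-8-(trimethylsilyl)oct-6-en-1-yl trifluoromethanesulfonate
Product: 12 {[(1R,2S,4S)-2-bromo-1-methyl-4-(prop-1-en-2-yl)cyclohexyl]oxy}triethylsilane, via bromonium triflate 10 (not isolated), via β-silyl cation triflate 11 (not isolated)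
Conditions: 2,6-di-tert-butyl-4-methylpyridine (1.5 equiv), (CF3)2CHOH–CH2Cl2 1:1, 0.005 M, −20 °C to rt
Reagents that add atoms: none
Why: Proposed new method: in the strongly ionising and barely nucleophilic fluoro alcohol the C–OTf bond of 9 should break with backside help from the bromine on C2 to give bromonium ion 10 (a three-membered ring of C2, C3 and Br), the allylsilane π bond then attacks the primary carbon C3 opposite to bromine, and the tertiary β-silyl cation 11 sheds silicon so that only the isopropenyl isomer can form, while a direct SN2 attack of the π bond on the triflate carbon would end in the same product. The closest known reactions are the anchimerically assisted solvolysis of enantioenriched β-bromo sulfonates in fluorinated alcohols, the π-route cyclisation of alkenyl sulfonates and allylsilane-terminated cation–olefin cyclisations, but their combination on a primary β-bromo triflate has not been tried. The cyclohexane closes 6-endo with respect to the bromonium ring and 6-exo-trig with respect to the C4=C2' olefin. C1 and C2 pass through unchanged because bromine never leaves C2 and only the C3–Br bond of 10 is broken, and the new centre C4 is set by a chair transition state in which Br (anti to the forming C3–C4 bond), the C1 methyl and the C2' arm are equatorial and only the silyloxy group is axial, which corresponds to (4S). The step needs attack at C3 rather than at C2 (5-exo), which the substrate secures because C2 is secondary, neopentyl-like and next to the electron-poor oxygenated C1, and it needs bromine to stay off the electron-rich olefin, which is secured by the absence of any free electrophilic bromine source and by high dilution against intermolecular bromonium transfer. The hindered pyridine takes up the acid released, so that neither the allylsilane nor the silyl ether is protonated.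

Step 8
Reactants: 12 {[(1R,2S,4S)-2-bromo-1-methyl-4-(prop-1-en-2-yl)cyclohexyl]oxy}triethylsilane
Product: 14 1-[(1S,3S,4R)-3-bromo-4-methyl-4-(triethylsilyloxy)cyclohexyl]ethan-1-one, via secondary ozonide 13 (not isolated)
Conditions: O3, CH2Cl2, −78 °C; then Me2S, −78 °C to rt
Reagents that add atoms: ozone [O-][O+]=O
Why: Ozonolysis (Criegee mechanism) of the only C=C bond with reductive work-up gives the methyl ketone without touching bromide, silyl ether or the three stereocentres, and ring C4 now carries its acetyl group in the thermodynamically preferred equatorial position.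

Step 9
Reactants: 14 1-[(1S,3S,4R)-3-bromo-4-methyl-4-(triethylsilyloxy)cyclohexyl]ethan-1-one; 15 triethyl phosphonoacetate
Product: 17 ethyl (2E)-3-[(1S,3S,4R)-3-bromo-4-methyl-4-(triethylsilyloxy)cyclohexyl]but-2-enoate, via sodium phosphonate 16 (not isolated)
Conditions: 15, NaH (slightly less than 15), THF, 0 °C; then 14, 0 to 40 °C
Reagents that add atoms: 15 triethyl phosphonoacetate CCOC(=O)CP(=O)(OCC)OCC
Why: The Horner–Wadsworth–Emmons olefination of a methyl ketone with a branched cyclohexyl group puts the ester trans to the larger ring substituent, so the (E)-enoate should prevail (any (Z)-isomer is removed by chromatography), and the stabilised anion is too weak a base to enolise 14 towards the bromide.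

Step 10
Reactants: 17 ethyl (2E)-3-[(1S,3S,4R)-3-bromo-4-methyl-4-(triethylsilyloxy)cyclohexyl]but-2-enoate
Product: 18 (2E)-3-[(1S,3S,4R)-3-bromo-4-methyl-4-(triethylsilyloxy)cyclohexyl]but-2-en-1-ol
Conditions: i-Bu2AlH (2.2 equiv), CH2Cl2, −78 °C
Reagents that add atoms: none
Why: The 1,2-reduction of a conjugated ester with i-Bu2AlH at low temperature gives the allylic alcohol and leaves the secondary bromide, the silyl ether and the olefin geometry untouched.

Step 11
Reactants: 18 (2E)-3-[(1S,3S,4R)-3-bromo-4-methyl-4-(triethylsilyloxy)cyclohexyl]but-2-en-1-ol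
Product: 19 (2E)-3-[(1S,3S,4R)-3-bromo-4-methyl-4-(triethylsilyloxy)cyclohexyl]but-2-enal
Conditions: activated MnO2 (excess), CH2Cl2, rt
Reagents that add atoms: none
Why: The MnO2 oxidation is selective for allylic alcohols, runs under neutral conditions and keeps the (E) geometry.

Step 12
Reactants: 19 (2E)-3-[(1S,3S,4R)-3-bromo-4-methyl-4-(triethylsilyloxy)cyclohexyl]but-2-enal; 20 bis[(pinacolato)boryl]methane
Product: 22 2-{(1E,3E)-4-[(1S,3S,4R)-3-bromo-4-methyl-4-(triethylsilyloxy)cyclohexyl]penta-1,3-dien-1-yl}-4,4,5,5-tetramethyl-1,3,2-dioxaborolane, via lithiated bis(boronate) 21 (not isolated)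
Conditions: 20, lithium 2,2,6,6-tetramethylpiperidide (from the amine and n-BuLi), THF, 0 °C; then 19, −78 °C to rt
Reagents that add atoms: 20 bis[(pinacolato)boryl]methane CC1(C)OB(CB2OC(C)(C)C(C)(C)O2)OC1(C)C
Why: In the boron–Wittig olefination the lithiated geminal bis(boronate) adds 1,2 to the enal and syn B–O elimination from the less crowded adduct gives the (E)-alkenyl boronate, so C5' and boron arrive in one aprotic operation that cannot add solvent to the enal or disturb the bromide.

Step 13
Reactants: 23 (S)-sulcatol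
Product: 24 (2S)-6-methylhept-5-en-2-yl 2,4,6-triisopropylbenzoate
Conditions: 2,4,6-triisopropylbenzoyl chloride, pyridine, DMAP, 60 °C
Reagents that add atoms: 2,4,6-triisopropylbenzoyl chloride CC(C)c1cc(C(C)C)c(C(=O)Cl)c(C(C)C)c1
Why: DMAP-catalysed O-acylation does not touch the C–O bond of the stereocentre, so the (S) configuration is kept.

Step 14
Reactants: 22 2-{(1E,3E)-4-[(1S,3S,4R)-3-bromo-4-methyl-4-(triethylsilyloxy)cyclohexyl]penta-1,3-dien-1-yl}-4,4,5,5-tetramethyl-1,3,2-dioxaborolane; 24 (2S)-6-methylhept-5-en-2-yl 2,4,6-triisopropylbenzoate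
Product: 28 (6S,7E,9E)-10-[(1S,3S,4R)-3-bromo-4-methyl-4-(triethylsilyloxy)cyclohexyl]-2,6-dimethylundeca-2,7,9-trien-6-ol, via lithiated benzoate 25 (not isolated), via boronate complex 26 (not isolated), via tertiary boronic ester 27 (not isolated)
Conditions: 24 (1.6 equiv), s-BuLi (1.5 equiv), TMEDA, cyclopentyl methyl ether, −60 °C; then 22 (1.0 equiv), −60 °C to rt; then H2O2, NaOH aq., THF, 0 °C
Reagents that add atoms: 24 (2S)-6-methylhept-5-en-2-yl 2,4,6-triisopropylbenzoate CC(C)=CCC[C@H](C)OC(=O)c1c(C(C)C)cc(C(C)C)cc1C(C)C; hydrogen peroxide OO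
Why: In this lithiation–borylation the carbonyl-directed deprotonation gives a configurationally stable tertiary organolithium with retention, boron is taken up with retention, the dienyl group migrates anti to the departing carboxylate (Matteson-type 1,2-metallate shift, inversion at carbon) and oxidation with retention gives the (6'S)-carbinol with the (E,E)-diene intact, while capture of the organolithium by boron at −60 °C is expected to outrun any attack on the secondary bromide.

Step 15
Reactants: 28 (6S,7E,9E)-10-[(1S,3S,4R)-3-bromo-4-methyl-4-(triethylsilyloxy)cyclohexyl]-2,6-dimethylundeca-2,7,9-trien-6-ol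
Product: 29 (1R,2S,4S)-2-bromo-4-[(2E,4E,6S)-6-hydroxy-6,10-dimethylundeca-2,4,9-trien-2-yl]-1-methylcyclohexan-1-ol
Conditions: Bu4NF, AcOH (1:1), THF, 0 °C to rt
Reagents that add atoms: none
Why: Buffered fluoride desilylation frees the C1 hydroxyl without acid that would ionise the dienylic C6' carbinol, and epoxide formation is not possible because the axial C1 oxygen and the equatorial C2 bromine are not anti-periplanar.

## Compound list

1 | geranyl acetate, (2E)-3,7-dimethylocta-2,6-dien-1-yl acetate | CC(C)=CCC/C(C)=C/COC(C)=O | starting material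
2 | (2E,6E)-8-hydroxy-3,7-dimethylocta-2,6-dien-1-yl acetate | OC/C(C)=C/CC/C(C)=C/COC(C)=O | intermediate
3 | (2E,6E)-8-chloro-3,7-dimethylocta-2,6-dien-1-yl acetate | ClC/C(C)=C/CC/C(C)=C/COC(C)=O | intermediate
4 | (2E,6E)-3,7-dimethyl-8-(trichlorosilyl)octa-2,6-dien-1-yl acetate | Cl[Si](Cl)(Cl)C/C(C)=C/CC/C(C)=C/COC(C)=O | intermediate
5 | (2E,6E)-3,7-dimethyl-8-(trimethylsilyl)octa-2,6-dien-1-ol | C[Si](C)(C)C/C(C)=C/CC/C(C)=C/CO | intermediate
6 | {(2R,3R)-3-methyl-3-[(3E)-4-methyl-5-(trimethylsilyl)pent-3-en-1-yl]oxiran-2-yl}methanol | C[Si](C)(C)C/C(C)=C/CC[C@@]1(C)O[C@@H]1CO | intermediate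
7 | (2S,3R,6E)-2-bromo-3,7-dimethyl-8-(trimethylsilyl)oct-6-ene-1,3-diol | C[Si](C)(C)C/C(C)=C/CC[C@@](C)(O)[C@@H](Br)CO | intermediate
8 | (2S,3R,6E)-2-bromo-3-hydroxy-3,7-dimethyl-8-(trimethylsilyl)oct-6-en-1-yl trifluoromethanesulfonate | C[Si](C)(C)C/C(C)=C/CC[C@@](C)(O)[C@@H](Br)COS(=O)(=O)C(F)(F)F | intermediate
9 | (2S,3R,6E)-2-bromo-3,7-dimethyl-3-(triethylsilyloxy)-8-(trimethylsilyl)oct-6-en-1-yl trifluoromethanesulfonate | C[Si](C)(C)C/C(C)=C/CC[C@@](C)(O[Si](CC)(CC)CC)[C@@H](Br)COS(=O)(=O)C(F)(F)F | intermediate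
10 | bromonium (bromiranium) triflate spanning geranyl C1 and C2 (ring C3 and C2), side chain as in 9 | C[Si](C)(C)C/C(C)=C/CC[C@@](C)(O[Si](CC)(CC)CC)[C@@H]1C[Br+]1.[O-]S(=O)(=O)C(F)(F)F | intermediate
11 | cyclised tertiary β-silyl carbocation (cation at C2', CH2SiMe3 still attached), triflate salt | C[Si](C)(C)C[C+](C)[C@H]1CC[C@@](C)(O[Si](CC)(CC)CC)[C@@H](Br)C1.[O-]S(=O)(=O)C(F)(F)F | intermediate
12 | {[(1R,2S,4S)-2-bromo-1-methyl-4-(prop-1-en-2-yl)cyclohexyl]oxy}triethylsilane | C=C(C)[C@H]1CC[C@@](C)(O[Si](CC)(CC)CC)[C@@H](Br)C1 | intermediate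
13 | secondary ozonide of 12, a 3-methyl-1,2,4-trioxolan-3-yl group on ring C4 (mixture at the trioxolane carbon) | CC1(OCOO1)[C@H]2CC[C@@](C)(O[Si](CC)(CC)CC)[C@@H](Br)C2 | intermediate
14 | 1-[(1S,3S,4R)-3-bromo-4-methyl-4-(triethylsilyloxy)cyclohexyl]ethan-1-one | CC(=O)[C@H]1CC[C@@](C)(O[Si](CC)(CC)CC)[C@@H](Br)C1 | intermediate
15 | triethyl phosphonoacetate | CCOC(=O)CP(=O)(OCC)OCC | starting material
16 | sodium salt of triethyl phosphonoacetate | [Na+].CCOC(=O)[CH-]P(=O)(OCC)OCC | intermediate
17 | ethyl (2E)-3-[(1S,3S,4R)-3-bromo-4-methyl-4-(triethylsilyloxy)cyclohexyl]but-2-enoate | CCOC(=O)/C=C(\C)[C@H]1CC[C@@](C)(O[Si](CC)(CC)CC)[C@@H](Br)C1 | intermediate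
18 | (2E)-3-[(1S,3S,4R)-3-bromo-4-methyl-4-(triethylsilyloxy)cyclohexyl]but-2-en-1-ol | OC/C=C(\C)[C@H]1CC[C@@](C)(O[Si](CC)(CC)CC)[C@@H](Br)C1 | intermediate
19 | (2E)-3-[(1S,3S,4R)-3-bromo-4-methyl-4-(triethylsilyloxy)cyclohexyl]but-2-enal | O=C/C=C(\C)[C@H]1CC[C@@](C)(O[Si](CC)(CC)CC)[C@@H](Br)C1 | intermediate
20 | bis[(pinacolato)boryl]methane | CC1(C)OB(CB2OC(C)(C)C(C)(C)O2)OC1(C)C | starting material
21 | lithiobis[(pinacolato)boryl]methane | [Li]C(B1OC(C)(C)C(C)(C)O1)B1OC(C)(C)C(C)(C)O1 | intermediate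
22 | 2-{(1E,3E)-4-[(1S,3S,4R)-3-bromo-4-methyl-4-(triethylsilyloxy)cyclohexyl]penta-1,3-dien-1-yl}-4,4,5,5-tetramethyl-1,3,2-dioxaborolane | CC1(C)OB(/C=C/C=C(\C)[C@H]2CC[C@@](C)(O[Si](CC)(CC)CC)[C@@H](Br)C2)OC1(C)C | intermediate
23 | (S)-sulcatol, (2S)-6-methylhept-5-en-2-ol | CC(C)=CCC[C@H](C)O | starting material
24 | (2S)-6-methylhept-5-en-2-yl 2,4,6-triisopropylbenzoate | CC(C)=CCC[C@H](C)OC(=O)c1c(C(C)C)cc(C(C)C)cc1C(C)C | intermediate
25 | (2S)-2-lithio-6-methylhept-5-en-2-yl 2,4,6-triisopropylbenzoate | CC(C)=CCC[C@]([Li])(C)OC(=O)c1c(C(C)C)cc(C(C)C)cc1C(C)C | intermediate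
26 | lithium boronate complex: boron of 22 bound with retention to the carbanion carbon of 25 | CC(C)=CCC[C@]([B-]1(OC(C)(C)C(C)(C)O1)/C=C/C=C(\C)[C@H]2CC[C@@](C)(O[Si](CC)(CC)CC)[C@@H](Br)C2)(C)OC(=O)c3c(C(C)C)cc(C(C)C)cc3C(C)C.[Li+] | intermediate
27 | tertiary allylic boronic ester: 28 with Bpin in place of the C6' hydroxyl, (6'R) because boron ranks last | CC(C)=CCC[C@@](B1OC(C)(C)C(C)(C)O1)(C)/C=C/C=C(\C)[C@H]2CC[C@@](C)(O[Si](CC)(CC)CC)[C@@H](Br)C2 | intermediate
28 | (6S,7E,9E)-10-[(1S,3S,4R)-3-bromo-4-methyl-4-(triethylsilyloxy)cyclohexyl]-2,6-dimethylundeca-2,7,9-trien-6-ol | CC(C)=CCC[C@](C)(O)/C=C/C=C(\C)[C@H]1CC[C@@](C)(O[Si](CC)(CC)CC)[C@@H](Br)C1 | intermediate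
29 | (1R,2S,4S)-2-bromo-4-[(2E,4E,6S)-6-hydroxy-6,10-dimethylundeca-2,4,9-trien-2-yl]-1-methylcyclohexan-1-ol (CNP0308936.2) | CC(C)=CCC[C@](C)(O)/C=C/C=C(\C)[C@H]1CC[C@@](C)(O)[C@@H](Br)C1 | target

## Step count

Total step count: 15.
Longest linear sequence: 14 (steps 1–12, 14 and 15; step 13 is the side branch).

## Steps most likely to fail

**1. Step 7 (bears the label "Proposed new method:").**
- What may go wrong:
  - Ionisation of the primary triflate may be too slow.
  - Bromine may be handed over from the bromonium ion to the electron-rich allylsilane olefin.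
  - The π bond may attack 5-exo at C2.
  - The silyl ether oxygen may capture C2.
  - The two chairs may be poorly discriminated, which would lower the facial selectivity at C4.
- Fallback: known chemistry that sets out from bromodiol 7 and comes back at methyl ketone 14. The same C3–C4 bond is closed by an enolate instead of a π bond. TsCl in pyridine converts the primary hydroxyl of 7 into hydroxy tosylate F1. Et3SiOTf/2,6-lutidine gives silyl ether F2. Protodesilylation of the allylsilane with allylic shift (CF3CO2H, CH2Cl2, −20 °C) gives the 1,1-disubstituted olefin F3. Ozonolysis through ozonide F4 (O3, then Me2S) gives keto tosylate F5. KN(SiMe3)2 in THF (−78 °C to rt, enolates left to equilibrate) then closes the ring 6-exo-tet through the more substituted potassium enolate F6. The eight-membered closure from the methyl-side enolate cannot compete. The product is 14, in which the acetyl group can settle in the equatorial position because C4 is enolisable.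

**2. Step 5.**
- What may go wrong:
  - Regiocontrol may be lost, with bromide attacking the tertiary C3 if the opening takes on carbocation character.
  - The crowded trisubstituted epoxide may open sluggishly.
- Fallback: sets out from epoxy alcohol 6 and comes back at triflate 9. The boron chelate is given up, and steric bias alone steers a soft bromide on an O-protected substrate. Et3SiCl/imidazole gives epoxy silyl ether F7. Li2NiBr4 in THF opens it by plain SN2 attack at the less substituted C2 to give bromohydrin F8. Et3SiOTf/2,6-lutidine gives bis(silyl) ether F9. Pyridinium p-toluenesulfonate in MeOH–CH2Cl2 at 0 °C removes only the primary silyl group to give alcohol F10. Tf2O with 2,6-di-tert-butyl-4-methylpyridine at −78 °C then gives 9.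

**3. Step 14.**
- What may go wrong:
  - Deprotonation may be incomplete, so that leftover s-BuLi consumes the valuable boronate.
  - Halogen–metal exchange or elimination may occur at the C2 bromide.
  - The 1,2-shift in the crowded boronate complex may be slow.
- Fallback: sets out from lithiated benzoate 25 and ketone 14 and comes back at 28. No organolithium ever meets the bromide, and the union becomes an sp2–sp2 coupling at C3'–C4'. An excess of cheap vinylboronic acid pinacol ester traps 25 as boronate complex F11. This rearranges to tertiary allylic boronic ester F12, and H2O2/NaOH gives (S)-linalool F13. Ketone 14 is condensed with 21 (boron–Wittig on the ketone) to the (E)-alkenyl boronate F14, which is freed from any (Z)-isomer by chromatography. NaOH followed by I2 converts it with retention into (E)-alkenyl iodide F15. A silver-assisted Heck reaction of F15 with F13 (Pd(OAc)2, Ag2CO3, DMF, rt) gives 28. Zerovalent palladium inserts into the alkenyl C–I bond far faster than into the secondary C–Br bond, and the quaternary carbinol allows β-hydride loss only towards the (E)-diene.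

## Further compounds

F1 | step 7 | (2S,3R,6E)-2-bromo-3-hydroxy-3,7-dimethyl-8-(trimethylsilyl)oct-6-en-1-yl 4-methylbenzenesulfonate | C[Si](C)(C)C/C(C)=C/CC[C@@](C)(O)[C@@H](Br)COS(=O)(=O)c1ccc(C)cc1
F2 | step 7 | (2S,3R,6E)-2-bromo-3,7-dimethyl-3-(triethylsilyloxy)-8-(trimethylsilyl)oct-6-en-1-yl 4-methylbenzenesulfonate | C[Si](C)(C)C/C(C)=C/CC[C@@](C)(O[Si](CC)(CC)CC)[C@@H](Br)COS(=O)(=O)c1ccc(C)cc1
F3 | step 7 | (2S,3R)-2-bromo-3,7-dimethyl-3-(triethylsilyloxy)oct-7-en-1-yl 4-methylbenzenesulfonate | C=C(C)CCC[C@@](C)(O[Si](CC)(CC)CC)[C@@H](Br)COS(=O)(=O)c1ccc(C)cc1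
F4 | step 7 | secondary ozonide of F3 (mixture at the trioxolane carbon) | CC1(OCOO1)CCC[C@@](C)(O[Si](CC)(CC)CC)[C@@H](Br)COS(=O)(=O)c2ccc(C)cc2
F5 | step 7 | (2S,3R)-2-bromo-3-methyl-7-oxo-3-(triethylsilyloxy)octyl 4-methylbenzenesulfonate | CC(=O)CCC[C@@](C)(O[Si](CC)(CC)CC)[C@@H](Br)COS(=O)(=O)c1ccc(C)cc1
F6 | step 7 | more substituted potassium enolate of F5 | CC([O-])=CCC[C@@](C)(O[Si](CC)(CC)CC)[C@@H](Br)COS(=O)(=O)c1ccc(C)cc1.[K+]
F7 | step 5 | triethyl({(2R,3R)-3-methyl-3-[(3E)-4-methyl-5-(trimethylsilyl)pent-3-en-1-yl]oxiran-2-yl}methoxy)silane | C[Si](C)(C)C/C(C)=C/CC[C@@]1(C)O[C@@H]1CO[Si](CC)(CC)CC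
F8 | step 5 | (2S,3R,6E)-2-bromo-3,7-dimethyl-1-(triethylsilyloxy)-8-(trimethylsilyl)oct-6-en-3-ol | C[Si](C)(C)C/C(C)=C/CC[C@@](C)(O)[C@@H](Br)CO[Si](CC)(CC)CC
F9 | step 5 | (2S,3R,6E)-2-bromo-3,7-dimethyl-1,3-bis(triethylsilyloxy)-8-(trimethylsilyl)oct-6-ene | C[Si](C)(C)C/C(C)=C/CC[C@@](C)(O[Si](CC)(CC)CC)[C@@H](Br)CO[Si](CC)(CC)CC
F10 | step 5 | (2S,3R,6E)-2-bromo-3,7-dimethyl-3-(triethylsilyloxy)-8-(trimethylsilyl)oct-6-en-1-ol | C[Si](C)(C)C/C(C)=C/CC[C@@](C)(O[Si](CC)(CC)CC)[C@@H](Br)CO
F11 | step 14 | lithium boronate complex of 25 with vinylboronic acid pinacol ester | CC(C)=CCC[C@]([B-]1(C=C)OC(C)(C)C(C)(C)O1)(C)OC(=O)c2c(C(C)C)cc(C(C)C)cc2C(C)C.[Li+]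
F12 | step 14 | 2-[(3R)-3,7-dimethylocta-1,6-dien-3-yl]-4,4,5,5-tetramethyl-1,3,2-dioxaborolane | CC(C)=CCC[C@@](B1OC(C)(C)C(C)(C)O1)(C)C=C
F13 | step 14 | (S)-linalool, (3S)-3,7-dimethylocta-1,6-dien-3-ol | CC(C)=CCC[C@](C)(O)C=C
F14 | step 14 | 2-{(1E)-2-[(1S,3S,4R)-3-bromo-4-methyl-4-(triethylsilyloxy)cyclohexyl]prop-1-en-1-yl}-4,4,5,5-tetramethyl-1,3,2-dioxaborolane | CC1(C)OB(/C=C(\C)[C@H]2CC[C@@](C)(O[Si](CC)(CC)CC)[C@@H](Br)C2)OC1(C)C
F15 | step 14 | ({(1R,2S,4S)-2-bromo-4-[(1E)-1-iodoprop-1-en-2-yl]-1-methylcyclohexyl}oxy)triethylsilane | I/C=C(\C)[C@H]1CC[C@@](C)(O[Si](CC)(CC)CC)[C@@H](Br)C1
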